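**Retrosynthetic overview**
- The target comes from its bis-MOM ether, and that from an achiral isoflavone. One Ru–H transfer-hydrogenation cascade (C2=C3, then C4=O under dynamic kinetic resolution, then the ionised C4–OH) sets C3. It follows the sequence isoflavone → isoflavanone → isoflavanol → isoflavan.
- The isoflavone comes from an acyclic formyl deoxybenzoin that carries a prenyl ether on ring A and a 1,1-dimethylpropargyl ether on ring B. One thermolysis builds both oxygen heterocycles.
- Ring order in that flask: the dimethylpyran ring closes first, by oxa-6π closure on O2' of the same vinyl o-quinone methide that an oxidised 3'-prenylphenol would give. A para-Claisen–Cope shift then puts prenyl on C6 and frees the ring A phenol. That phenol closes the pyranone ring through the 2-hydroxyisoflavanone, which loses water.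
- The formyl deoxybenzoin comes from a chalcone by enone-selective epoxidation and a 1,2-shift. This is the isoflavone-synthase-type change from a 1,3-diaryl to a 1,2-diaryl skeleton, and it leaves the other π-bonds untouched.
- The chalcone comes from a Claisen–Schmidt union of two doubly O-alkylated blocks, made from 2',4'-dihydroxy-6'-methoxyacetophenone and 2,4-dihydroxybenzaldehyde.

Assumption: ketone 1 is bought as a catalogue compound, and operations run in one flask or on crude, unpurified material count as one step (prenyl = 3-methylbut-2-enyl, MOM = methoxymethyl).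

Step 1
Reactants: 1 1-(2,4-dihydroxy-6-methoxyphenyl)ethanone
Product: 3 1-[2-methoxy-4-(methoxymethoxy)-6-(prenyloxy)phenyl]ethanone, via 4-O-MOM ketone 2 (not isolated)
Conditions: K2CO3 (3.5 equiv), MOMCl (1.05 equiv), acetone, 0 °C to rt; then prenyl bromide (1.5 equiv), reflux
Reagents that add atoms: chloromethyl methyl ether COCCl; prenyl bromide CC(C)=CCBr
Why: Sequential Williamson etherification works because the free 4-OH reacts first while the 2-OH is held in a hydrogen bond to the ketone, and this chelated phenol is alkylated by the allylic bromide only at reflux; no stereocentre is formed.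

Step 2
Reactants: 4 2,4-dihydroxybenzaldehyde
Product: 6 4-(methoxymethoxy)-2-(2-methylbut-3-yn-2-yloxy)benzaldehyde, via 4-O-MOM aldehyde 5 (not isolated)
Conditions: K2CO3 (3.5 equiv), MOMCl (1.05 equiv), MeCN, 0 °C to rt; then 3-chloro-3-methylbut-1-yne (2 equiv), KI (cat.), CuI (10 mol %), 70 °C
Reagents that add atoms: chloromethyl methyl ether COCCl; 3-chloro-3-methylbut-1-yne CC(C)(Cl)C#C
Why: The same chelation-controlled Williamson selectivity blocks O4 first, and copper-catalysed propargylic etherification then places the tertiary propargyl group on the only phenol left (O2), which fixes which oxygen will end up in the pyran ring; no stereocentre is formed.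

Step 3
Reactants: 3 ring A ketone 1-[2-methoxy-4-(methoxymethoxy)-6-(prenyloxy)phenyl]ethanone; 6 ring B aldehyde 4-(methoxymethoxy)-2-(2-methylbut-3-yn-2-yloxy)benzaldehyde
Product: 7 (E)-1-[2-methoxy-4-(methoxymethoxy)-6-(prenyloxy)phenyl]-3-[4-(methoxymethoxy)-2-(2-methylbut-3-yn-2-yloxy)phenyl]prop-2-en-1-one
Conditions: KOH, EtOH, rt, 36 h
Reagents that add atoms: none
Why: Claisen–Schmidt condensation of a fully O-alkylated 2,4,6-trioxygenated acetophenone and a non-enolisable aldehyde gives the thermodynamic E-enone, and all ethers and the alkyne are stable to base.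

Step 4
Reactants: 7 (E)-chalcone
Product: 9 3-[2-methoxy-4-(methoxymethoxy)-6-(prenyloxy)phenyl]-2-[4-(methoxymethoxy)-2-(2-methylbut-3-yn-2-yloxy)phenyl]-3-oxopropanal (formyl deoxybenzoin; mainly enol; C2 labile), via trans-epoxide 8 (not isolated)
Conditions: 30% aq H2O2, NaOH, MeOH/THF, 0 °C to rt, neutral extractive work-up; then crude 8, BF3·OEt2 (0.2 equiv), CH2Cl2, −78 to −40 °C, pH 7 quench
Reagents that add atoms: hydrogen peroxide OO
Why: Weitz–Scheffer nucleophilic epoxidation attacks only the electron-poor enone and leaves the prenyl ether alkene and the alkyne alone, then the benzylic C–O bond of 8, activated by the ortho and para donors, ionises at low temperature and the aroyl group shifts to that carbon (House–Meinwald-type rearrangement of chalcone epoxides) to give the 1,2-diaryl skeleton, the two stereocentres of racemic 8 being erased because 9 enolises.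

Step 5
Reactants: 9 formyl deoxybenzoin
Product: 13 5-methoxy-7-(methoxymethoxy)-3-[5-(methoxymethoxy)-2,2-dimethyl-2H-chromen-8-yl]-6-prenyl-4H-chromen-4-one (isoflavone), via o-quinone methide 10 (not isolated), via prenylated phenol 11 (not isolated), via 2-hydroxyisoflavanone 12 (not isolated)
Conditions: PhNEt2, 190 °C, argon stream (water swept out), 3 h
Reagents that add atoms: none
Why: Proposed new method: three individually known thermal events are merged in one flask, namely the aryl propargyl ether Claisen rearrangement on ring B (only C3 is a free ortho position) followed by enolisation and a 1,5-H shift to the vinyl o-quinone methide 10, which closes by oxa-6π electrocyclisation on its single oxygen, then the para-Claisen–Cope sequence on ring A ([3,3] to the free ortho carbon, [3,3] on to the para carbon between OMOM and OMe), which delivers a normal prenyl group and the free phenol of 11, and finally addition of that phenol to the formyl carbon to give 12, which loses water; the closest known reaction types are the thermal chromene synthesis from aryl 1,1-dimethylpropargyl ethers and the para-Claisen–Cope prenyl shift of 2-prenyloxy-4,6-dialkoxyacetophenones in PhNEt2 near 200 °C, and no stereocentre survives.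

Step 6
Reactants: 13 isoflavone
Product: 16 (3R)-5-methoxy-7-(methoxymethoxy)-3-[5-(methoxymethoxy)-2,2-dimethyl-2H-chromen-8-yl]-6-prenylchroman (isoflavan bis-MOM ether), via racemising isoflavanone 14 (not isolated), via cis-isoflavan-4-ol 15 (not isolated)
Conditions: RuCl[(R,R)-TsDPEN](p-cymene) (5 mol %), HCO2H/Et3N 5:2, EtOAc, 45 °C, 48 h
Reagents that add atoms: none
Why: In this Noyori–Ikariya asymmetric transfer hydrogenation, Ru–H first adds 1,4 to the chromone to give 14, which racemises through its enol under Et3N, the (R,R) catalyst then reduces only the (3R) ketone to the cis (3R,4R) alcohol 15 (dynamic kinetic resolution, with the sense known for aryl alkyl ketones, where (R,R) gives the R carbinol), and the 2,4,6-trioxygenated benzylic alcohol ionises in the formic acid medium and takes a third hydride at C4, so C3 stays R while the unpolarised prenyl and chromene alkenes are inert to Ru–H.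

Step 7
Reactants: 16 (3R)-isoflavan bis-MOM ether
Product: 17 8-[(3R)-7-hydroxy-5-methoxy-6-prenylchroman-3-yl]-2,2-dimethyl-2H-chromen-5-ol (target)
Conditions: dilute HCl in MeOH, 40 °C, 2 h
Reagents that add atoms: none
Why: Acid-catalysed acetal exchange cleaves both aryl MOM ethers under conditions routinely tolerated by o-prenylphenols and 2,2-dimethylchromenes, and C3 carries no acidic or ionisable bond, so the R configuration is kept.

**Compound list**
1 | 1-(2,4-dihydroxy-6-methoxyphenyl)ethanone | CC(=O)c1c(O)cc(O)cc1OC | starting material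
2 | 1-[2-hydroxy-6-methoxy-4-(methoxymethoxy)phenyl]ethanone | CC(=O)c1c(O)cc(OCOC)cc1OC | intermediate
3 | 1-[2-methoxy-4-(methoxymethoxy)-6-(3-methylbut-2-enyloxy)phenyl]ethanone | CC(=O)c1c(OCC=C(C)C)cc(OCOC)cc1OC | intermediate
4 | 2,4-dihydroxybenzaldehyde | O=Cc1ccc(O)cc1O | starting material
5 | 2-hydroxy-4-(methoxymethoxy)benzaldehyde | O=Cc1ccc(OCOC)cc1O | intermediate
6 | 4-(methoxymethoxy)-2-(2-methylbut-3-yn-2-yloxy)benzaldehyde | O=Cc1ccc(OCOC)cc1OC(C)(C)C#C | intermediate
7 | (E)-chalcone from 3 and 6 | COCOc1cc(OC)c(C(=O)/C=C/c2ccc(OCOC)cc2OC(C)(C)C#C)c(OCC=C(C)C)c1 | intermediate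
8 | racemic trans-2,3-epoxide of 7 (one enantiomer drawn) | COCOc1cc(OC)c(C(=O)[C@@H]2O[C@H]2c3ccc(OCOC)cc3OC(C)(C)C#C)c(OCC=C(C)C)c1 | intermediate
9 | formyl deoxybenzoin (2-aryl-3-aryl-3-oxopropanal, mainly enol, C2 labile) | COCOc1cc(OC)c(C(=O)C(C=O)c2ccc(OCOC)cc2OC(C)(C)C#C)c(OCC=C(C)C)c1 | intermediate
10 | ring B o-quinone methide, 6-(3-methylbut-2-enylidene)cyclohexa-2,4-dienone form of 9 | COCOc1cc(OC)c(C(=O)C(C=O)C2=CC=C(OCOC)C(=CC=C(C)C)C2=O)c(OCC=C(C)C)c1 | intermediate
11 | 3-[2-hydroxy-6-methoxy-4-(methoxymethoxy)-5-prenylphenyl]-2-[5-(methoxymethoxy)-2,2-dimethyl-2H-chromen-8-yl]-3-oxopropanal | COCOc1cc(O)c(C(=O)C(C=O)c2ccc(OCOC)c3c2OC(C)(C)C=C3)c(OC)c1CC=C(C)C | intermediate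
12 | 2-hydroxyisoflavanone (lactol of 11, mixture of diastereomers) | COCOc1cc2OC(O)C(c3ccc(OCOC)c4c3OC(C)(C)C=C4)C(=O)c2c(OC)c1CC=C(C)C | intermediate
13 | 5-methoxy-7-(methoxymethoxy)-3-[5-(methoxymethoxy)-2,2-dimethyl-2H-chromen-8-yl]-6-prenyl-4H-chromen-4-one | COCOc1cc2occ(-c3ccc(OCOC)c4c3OC(C)(C)C=C4)c(=O)c2c(OC)c1CC=C(C)C | intermediate
14 | 2,3-dihydro derivative of 13 (isoflavanone, racemising at C3) | COCOc1cc2OCC(c3ccc(OCOC)c4c3OC(C)(C)C=C4)C(=O)c2c(OC)c1CC=C(C)C | intermediate
15 | (3R,4R)-cis-isoflavan-4-ol | COc1c(CC=C(C)C)c(OCOC)cc2c1[C@H](O)[C@H](c1ccc(OCOC)c3c1OC(C)(C)C=C3)CO2 | intermediate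
16 | (3R)-isoflavan bis-MOM ether | COc1c(CC=C(C)C)c(OCOC)cc2c1C[C@H](c1ccc(OCOC)c3c1OC(C)(C)C=C3)CO2 | intermediate
17 | 8-[(3R)-7-hydroxy-5-methoxy-6-(3-methylbut-2-enyl)chroman-3-yl]-2,2-dimethyl-2H-chromen-5-ol (CNP0119857.1) | COc1c(CC=C(C)C)c(O)cc2c1C[C@H](c1ccc(O)c3c1OC(C)(C)C=C3)CO2 | target

**Totals**
- Total step count: 7.
- Longest linear sequence: 6 (step 1 or 2, then steps 3 to 7).

**Steps most likely to fail**

Step 5 (thermal double-ring cascade). The heat-sensitive formyl ketone may lose its formyl group, or the prenyl shift may stop at the ortho carbon.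
The fallback sets out from chalcone 7 and comes back at isoflavone 13. It runs both sigmatropic events on the thermally robust chalcone before any oxidation. Heating 7 in PhNEt2 at 190 °C gives the 5'-prenylated, chromene-fused 2'-hydroxychalcone F1. K2CO3 and allyl bromide convert it into the 2'-O-allyl chalcone F2. H2O2/NaOH gives the trans-epoxide F3, and BF3·OEt2 at −78 °C gives the 2'-O-allyl formyl deoxybenzoin F4. Pd(PPh3)4 and morpholine remove the allyl group at rt, and the freed phenol 11 closes and dehydrates to 13 without strong heating.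

Step 6 (triple hydride cascade). The hindered, electron-rich chromone may resist 1,4-reduction. The long-lived C4 cation may also lose H3 to an isoflavene and erode the ee.
The fallback sets out from 13 and comes back at 16. It separates the three reductions and removes the oxygen by a radical path, so no cation is involved. LiBH(s-Bu)3 in THF at −78 °C gives isolated racemic 14. RuCl[(R,R)-TsDPEN](p-cymene) with HCO2Na in water/EtOAc, free of acid, stops at isolated 15. NaH, CS2 and MeI give the S-methyl xanthate F5. Bu3SnH and AIBN in toluene at 80 °C (Barton–McCombie deoxygenation) then give 16 with C3 untouched.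

Step 4 (epoxidation and 1,2-shift). The donor-rich enone may epoxidise slowly. The Lewis acid may trigger a hydride shift to the 1,2-diketone, or strip the allylic and propargylic ethers.
The fallback sets out from ketone 3 (together with aldehyde 6) and comes back at 9. It bypasses the chalcone by a true 1,2-aryl shift. LiN(SiMe3)2 and 2,2,2-trifluoroethyl trifluoroacetate give the trifluoroacetyl ketone F6. MsN3, Et3N and water in MeCN (detrifluoroacetylative diazo transfer) give the diazoketone F7. HBF4·OEt2 (10 mol %) in CH2Cl2 at −78 °C adds F7 to aldehyde 6, and the electron-rich aryl group migrates to the diazonium carbon as nitrogen leaves, giving 9 directly.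

**Further compounds**
F1 | step 5 | (E)-1-[2-hydroxy-6-methoxy-4-(methoxymethoxy)-5-prenylphenyl]-3-[5-(methoxymethoxy)-2,2-dimethyl-2H-chromen-8-yl]prop-2-en-1-one | COCOc1cc(O)c(C(=O)/C=C/c2ccc(OCOC)c3c2OC(C)(C)C=C3)c(OC)c1CC=C(C)C
F2 | step 5 | 2'-O-allyl ether of F1 | COCOc1cc(OCC=C)c(C(=O)/C=C/c2ccc(OCOC)c3c2OC(C)(C)C=C3)c(OC)c1CC=C(C)C
F3 | step 5 | racemic trans-epoxide of F2 (one enantiomer drawn) | COCOc1cc(OCC=C)c(C(=O)[C@@H]2O[C@H]2c3ccc(OCOC)c4c3OC(C)(C)C=C4)c(OC)c1CC=C(C)C
F4 | step 5 | 2'-O-allyl ether of 11 (formyl deoxybenzoin, C2 labile) | COCOc1cc(OCC=C)c(C(=O)C(C=O)c2ccc(OCOC)c3c2OC(C)(C)C=C3)c(OC)c1CC=C(C)C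
F5 | step 6 | O-[(3R,4R)-isoflavan-4-yl] S-methyl dithiocarbonate of 15 | COc1c(CC=C(C)C)c(OCOC)cc2c1[C@H](OC(=S)SC)[C@H](c1ccc(OCOC)c3c1OC(C)(C)C=C3)CO2
F6 | step 4 | 4,4,4-trifluoro-1-[2-methoxy-4-(methoxymethoxy)-6-(prenyloxy)phenyl]butane-1,3-dione | COCOc1cc(OC)c(C(=O)CC(=O)C(F)(F)F)c(OCC=C(C)C)c1
F7 | step 4 | 2-diazo-1-[2-methoxy-4-(methoxymethoxy)-6-(prenyloxy)phenyl]ethanone | COCOc1cc(OC)c(C(=O)C=[N+]=[N-])c(OCC=C(C)C)c1
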